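**Plan**

- The side chain is numbered C1' (benzylic CH2) to C11' (carbinol carbon of the 2-hydroxypropan-2-yl group). Retrosynthetic cuts, in order: the C1'–C2' benzyl–alkenyl bond (with the 3'-methyl), then the oxolane O–C10' bond together with the C11'–OH bond, then C4'–C5'.
- Forward: geraniol supplies C5'–C11'. Sharpless epoxidation, Payne-type hydrolysis and re-closure give a terminal epoxide, which a propargyl anion opens to the acyclic 6',7'-diol 9. The only ring, the oxolane, then arises by osmium-catalysed oxidative cyclization. Carboalumination/cross-coupling joins the arene, and saponification frees acid and phenol.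
- Enabling feature: in 9 the vicinal C6' (secondary)/C7' (tertiary) diol can chelate hexavalent osmium while O–C7' sits four atoms from C10' of the C10'=C11' alkene. The ring O–C10' bond and the C11'–O bond therefore form in one syn addition that can only give the 2,5-cis oxolane.
- Stereochemistry: C7' (R) comes from the catalytic epoxidation (its C–O bond is never broken), C6' (S) from the same event after one inversion, and C10' (S) is relayed from both by the osmium chelate (substrate control). The E-C2'=C3' alkene comes from syn carbometalation.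

Key step: step 5

Remark: the target is taken as (6'S,7'R,10'S) with the C6' carbon and the 2-hydroxypropan-2-yl group cis on the oxolane, which is what the SMILES encodes.

Step 1
Reactants: 1 geraniol
Product: 2 [(2R,3R)-3-methyl-3-(4-methylpent-3-en-1-yl)oxiran-2-yl]methanol
Conditions: Ti(OiPr)4 (5 mol %), D-(−)-diethyl tartrate (7.5 mol %), t-BuOOH, 4 Å MS, CH2Cl2, −20 °C
Reagents that add atoms: tert-butyl hydroperoxide, CC(C)(C)OO
Why: Sharpless asymmetric epoxidation; the titanium tartrate complex delivers oxygen to one enantioface of the E-allylic alcohol (D-(−)-tartrate should give the 2R,3R epoxide), and the remote C6=C7 alkene, lacking a directing hydroxyl, is left alone.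

Step 2
Reactants: 2 [(2R,3R)-3-methyl-3-(4-methylpent-3-en-1-yl)oxiran-2-yl]methanol
Product: 4 (2S,3R)-3,7-dimethyloct-6-ene-1,2,3-triol, via Payne-rearranged epoxy alkoxide 3 (not isolated)
Conditions: NaOH (0.5 M aq.), t-BuOH, 75 °C
Reagents that add atoms: water, O
Why: Payne rearrangement followed by hydroxide opening; the C1 alkoxide displaces the epoxide oxygen at C2 with inversion to give terminal epoxide 3, which hydroxide opens at its CH2, so C2 (future C6') becomes S while the C3–O bond (future C7', R) is never broken, and direct attack of hydroxide at C2 would lead to the same triol.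

Step 3
Reactants: 4 (2S,3R)-3,7-dimethyloct-6-ene-1,2,3-triol
Product: 6 (2R)-6-methyl-2-[(2S)-oxiran-2-yl]hept-5-en-2-ol, via primary monotosylate 5 (not isolated)
Conditions: TsCl, Et3N, Bu2SnO (2 mol %), CH2Cl2, 0 °C to rt; then K2CO3, MeOH, 0 °C, short contact time
Reagents that add atoms: none
Why: Tin-catalysed regioselective sulfonylation of the primary hydroxyl through the dibutylstannylene acetal, then Williamson-type 3-exo-tet closure by the secondary alkoxide; no bond to a stereocentre is broken, and displacement of tosylate is far faster than epoxide migration under carbonate.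

Step 4
Reactants: 6 (2R)-6-methyl-2-[(2S)-oxiran-2-yl]hept-5-en-2-ol; 7 trimethyl(prop-1-yn-1-yl)silane
Product: 9 (5S,6R)-6,10-dimethylundec-9-en-1-yne-5,6-diol, via C-silylated alkynyl diol 8 (not isolated)
Conditions: 7 (3.5 equiv), n-BuLi, THF, −78 to −20 °C; then 6, DMPU, −78 to 0 °C; then MeOH, K2CO3, rt
Reagents that add atoms: none
Why: Epoxide opening by a propargylic organolithium (SN2 at the unsubstituted epoxide carbon C5', remote from both stereocentres; lithiated 1-silylpropynes react at the propargylic carbon), followed by base-mediated protodesilylation of the alkynylsilane; the first equivalent of the lithium reagent is consumed by the tertiary hydroxyl.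

Step 5
Reactants: 9 (5S,6R)-6,10-dimethylundec-9-en-1-yne-5,6-diol
Product: 12 (1S)-1-[(2R,5S)-5-(2-hydroxypropan-2-yl)-2-methyloxolan-2-yl]pent-4-yn-1-ol, via hexavalent osmium glycolate 10 (not isolated), via tetravalent osmium chelate 11 (not isolated)
Conditions: K2OsO2(OH)4 (5 mol %), pyridine N-oxide (2 equiv), citric acid (0.75 equiv), Zn(OTf)2 (0.5 equiv), MeCN/aq. NaH2PO4–Na2HPO4 buffer (pH 6.5), 60 °C
Reagents that add atoms: pyridine N-oxide, [O-][n+]1ccccc1
Why: The diol condenses with hexavalent osmium to glycolate 10; acid activation (citric acid, Zn(OTf)2) makes the metal electrophilic, and the C10'=C11' alkene adds across the O(C7')–Os=O unit in an intramolecular syn [3+2] oxyosmylation to give tetravalent chelate 11, which is hydrolysed while pyridine N-oxide returns osmium to the hexavalent state. The closest known reaction type is the osmium-catalysed oxidative cyclization of 5,6-dihydroxyalkenes to 2,5-cis-tetrahydrofurans, the catalytic relative of the permanganate oxidative cyclization of 1,5-dienes. The oxolane closes in a 5-exo mode by O(C7')–C10' bond formation, and the exocyclic C11'–O bond forms in the same event. C10' is set by substrate control: the C6' oxygen and the new C11' oxygen are bound to the same osmium atom, so C6' and C11' must lie on the same face of the new ring, which with 6'S,7'R means 10'S, while C6' and C7' are untouched. The step needs the tertiary C7' oxygen and not the secondary C6' oxygen to become the ring oxygen, which the ring size secures (C7'–O gives a five-membered ring, C6'–O would need a six-membered one). It also needs the terminal alkyne to survive, which is expected because hexavalent osmium glycolates do not dihydroxylate, alkynes are poor partners for metal-oxo [3+2] addition, and the N-oxide does not build up octavalent osmium tetroxide.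

Step 6
Reactants: 13 methyl 4-hydroxy-3-methylbenzoate
Product: 14 methyl 4-[(2,2-dimethylpropanoyl)oxy]-3-methylbenzoate
Conditions: t-BuCOCl, Et3N, DMAP (cat.), CH2Cl2, 0 °C to rt
Reagents that add atoms: pivaloyl chloride, CC(C)(C)C(=O)Cl
Why: DMAP-catalysed acylation of the phenol; the pivalate should survive radical bromination and the organoaluminium step and is removed by the final saponification.

Step 7
Reactants: 14 methyl 4-[(2,2-dimethylpropanoyl)oxy]-3-methylbenzoate
Product: 15 methyl 3-(bromomethyl)-4-[(2,2-dimethylpropanoyl)oxy]benzoate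
Conditions: NBS (1.05 equiv), AIBN (cat.), PhCF3, 80 °C
Reagents that add atoms: N-bromosuccinimide, O=C1CCC(=O)N1Br
Why: Wohl–Ziegler benzylic bromination; the ring carries two acyl-type substituents and is deactivated toward electrophilic bromination, so the single benzylic methyl group is the reactive site.

Step 8
Reactants: 12 (1S)-1-[(2R,5S)-5-(2-hydroxypropan-2-yl)-2-methyloxolan-2-yl]pent-4-yn-1-ol; 15 methyl 3-(bromomethyl)-4-[(2,2-dimethylpropanoyl)oxy]benzoate
Product: 17 methyl 4-[(2,2-dimethylpropanoyl)oxy]-3-[(2E,6S)-6-hydroxy-6-[(2R,5S)-5-(2-hydroxypropan-2-yl)-2-methyloxolan-2-yl]-3-methylhex-2-en-1-yl]benzoate, via alkenyldimethylalane 16 (not isolated)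
Conditions: Me3Al (5 equiv), Cp2ZrCl2 (0.5 equiv), CH2Cl2, 0 °C to rt; volatiles removed; then 15, Pd(PPh3)4 (5 mol %), THF, rt; aq. KNaC4H4O6 work-up
Reagents that add atoms: trimethylaluminium, C[Al](C)C
Why: Negishi zirconium-catalysed carboalumination (syn addition of methyl to the internal and aluminium to the terminal alkyne carbon) followed by alkenyl–benzyl cross-coupling on zerovalent palladium with retention of alkene geometry, which fixes the E C2'=C3' bond; the two hydroxyls are carried as aluminium alkoxides, as in carboaluminations of pent-4-yn-1-ols.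

Step 9
Reactants: 17 methyl 4-[(2,2-dimethylpropanoyl)oxy]-3-[(2E,6S)-6-hydroxy-6-[(2R,5S)-5-(2-hydroxypropan-2-yl)-2-methyloxolan-2-yl]-3-methylhex-2-en-1-yl]benzoate
Product: 18 4-hydroxy-3-[(2E,6S)-6-hydroxy-6-[(2R,5S)-5-(2-hydroxypropan-2-yl)-2-methyloxolan-2-yl]-3-methylhex-2-en-1-yl]benzoic acid
Conditions: LiOH (aq., excess), THF/MeOH, 50 °C; then 1 M HCl to pH 3, 0 °C
Reagents that add atoms: lithium hydroxide, [Li+].[OH-]
Why: Saponification cleaves the aryl pivalate and the methyl benzoate in one operation; acidification is kept mild and cold because an ortho-allylic phenol of this kind can close to a chroman under strong acid.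

**Compound list**

1 | geraniol, (2E)-3,7-dimethylocta-2,6-dien-1-ol | CC(C)=CCC/C(C)=C/CO | starting material
2 | [(2R,3R)-3-methyl-3-(4-methylpent-3-en-1-yl)oxiran-2-yl]methanol | CC(C)=CCC[C@@]1(C)O[C@@H]1CO | intermediate
3 | sodium (2R)-6-methyl-2-[(2S)-oxiran-2-yl]hept-5-en-2-olate (formed in the flask) | CC(C)=CCC[C@@](C)([O-])[C@@H]1CO1.[Na+] | intermediate
4 | (2S,3R)-3,7-dimethyloct-6-ene-1,2,3-triol | CC(C)=CCC[C@@](C)(O)[C@@H](O)CO | intermediate
5 | (2S,3R)-2,3-dihydroxy-3,7-dimethyloct-6-en-1-yl 4-methylbenzenesulfonate (formed in the flask) | CC(C)=CCC[C@@](C)(O)[C@@H](O)COS(=O)(=O)c1ccc(C)cc1 | intermediate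
6 | (2R)-6-methyl-2-[(2S)-oxiran-2-yl]hept-5-en-2-ol | CC(C)=CCC[C@@](C)(O)[C@@H]1CO1 | intermediate
7 | trimethyl(prop-1-yn-1-yl)silane | CC#C[Si](C)(C)C | starting material
8 | (5S,6R)-6,10-dimethyl-1-(trimethylsilyl)undec-9-en-1-yne-5,6-diol (formed in the flask) | C[Si](C)(C)C#CCC[C@H](O)[C@](C)(O)CCC=C(C)C | intermediate
9 | (5S,6R)-6,10-dimethylundec-9-en-1-yne-5,6-diol | C#CCC[C@H](O)[C@](C)(O)CCC=C(C)C | intermediate
10 | cyclic hexavalent osmium glycolate of 9 (dioxo ester, spectator ligands omitted; formed in the flask) | C#CCC[C@@H]1O[Os](=O)(=O)O[C@]1(C)CCC=C(C)C | intermediate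
11 | tetravalent osmium chelate of 12 (oxo ester bridging the C6' and C11' oxygens, spectator ligands omitted; formed in the flask) | C#CCC[C@@H]1O[Os](=O)OC(C)(C)[C@@H]2CC[C@@]1(C)O2 | intermediate
12 | (1S)-1-[(2R,5S)-5-(2-hydroxypropan-2-yl)-2-methyloxolan-2-yl]pent-4-yn-1-ol | C#CCC[C@H](O)[C@@]1(C)CC[C@@H](C(C)(C)O)O1 | intermediate
13 | methyl 4-hydroxy-3-methylbenzoate | COC(=O)c1ccc(O)c(C)c1 | starting material
14 | methyl 4-[(2,2-dimethylpropanoyl)oxy]-3-methylbenzoate | COC(=O)c1ccc(OC(=O)C(C)(C)C)c(C)c1 | intermediate
15 | methyl 3-(bromomethyl)-4-[(2,2-dimethylpropanoyl)oxy]benzoate | COC(=O)c1ccc(OC(=O)C(C)(C)C)c(CBr)c1 | intermediate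
16 | (E)-alkenyldimethylalane of 12 with both hydroxyls as dimethylaluminium alkoxides (formed in the flask) | C[Al](C)/C=C(\C)CC[C@H](O[Al](C)C)[C@@]1(C)CC[C@@H](C(C)(C)O[Al](C)C)O1 | intermediate
17 | methyl 4-[(2,2-dimethylpropanoyl)oxy]-3-[(2E,6S)-6-hydroxy-6-[(2R,5S)-5-(2-hydroxypropan-2-yl)-2-methyloxolan-2-yl]-3-methylhex-2-en-1-yl]benzoate | C/C(=C\Cc1cc(C(=O)OC)ccc1OC(=O)C(C)(C)C)CC[C@H](O)[C@@]1(C)CC[C@@H](C(C)(C)O)O1 | intermediate
18 | 4-hydroxy-3-[(2E,6S)-6-hydroxy-6-[(2R,5S)-5-(2-hydroxypropan-2-yl)-2-methyloxolan-2-yl]-3-methylhex-2-en-1-yl]benzoic acid | C/C(=C\Cc1cc(C(=O)O)ccc1O)CC[C@H](O)[C@@]1(C)CC[C@@H](C(C)(C)O)O1 | target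

**Step count and risks**

Total step count: 9. Longest linear sequence: 7 (steps 1, 2, 3, 4, 5, 8, 9).

Steps most likely to fail:

1. Step 5. The glycolate of a hindered secondary/tertiary diol may form or turn over slowly. Octavalent osmium could then build up and dihydroxylate the alkene instead of cyclizing, or the secondary alcohol could be over-oxidized. The fallback sets out from 9 and comes back at 12. Shi epoxidation of the C10'=C11' alkene of 9 with the D-fructose-derived ketone (KHSO5, K2CO3, MeCN/dimethoxymethane/aq. buffer, 0 °C) should give (5S,6R)-8-[(2R)-3,3-dimethyloxiran-2-yl]-6-methyloct-1-yne-5,6-diol F1. Camphorsulfonic acid (cat.) in CH2Cl2 at 0 °C should then close the oxolane by 5-exo-tet attack of the C7' hydroxyl on C10' with inversion, which arrives at 12. C10' is then set by the catalyst and not by the substrate.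

2. Step 8. Residual Me3Al may transfer methyl to the benzylic palladium species, the aluminium alkoxide aggregates may slow transmetalation, and the organoalane may attack the ester groups. The fallback sets out from 12 and 15 and comes back at 17, with the roles of the partners reversed. Alane 16 is quenched with I2 (THF, −30 °C) to give (1S,4E)-1-[(2R,5S)-5-(2-hydroxypropan-2-yl)-2-methyloxolan-2-yl]-5-iodo-4-methylpent-4-en-1-ol F2. Bromide 15 is converted with Zn dust and LiCl in THF into bromo{[5-(methoxycarbonyl)-2-(pivaloyloxy)phenyl]methyl}zinc F3. Negishi coupling of F2 with an excess of F3 (Pd(OAc)2, SPhos, THF, rt) should give 17 with retention of the E geometry.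

3. Step 4. The tertiary lithium alkoxide next to the epoxide may send the epoxide back by Payne migration to the unreactive trisubstituted isomer. The basic reagent may also cause elimination, or react through its allenyl terminus. The fallback sets out from 6 and comes back at 9, and removes the neighbouring alkoxide altogether. N-(Trimethylsilyl)imidazole (CH2Cl2, rt) should give trimethyl{[(2R)-6-methyl-2-[(2S)-oxiran-2-yl]hept-5-en-2-yl]oxy}silane F4. Opening with lithiated 7 under Lewis-acid assistance (n-BuLi, BF3·OEt2, THF, −78 °C) should give (5S,6R)-6,10-dimethyl-1-(trimethylsilyl)-6-[(trimethylsilyl)oxy]undec-9-en-1-yn-5-ol F5. K2CO3 in MeOH should then remove both silyl groups to give 9.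

Further compounds
F1 | step 5 | (5S,6R)-8-[(2R)-3,3-dimethyloxiran-2-yl]-6-methyloct-1-yne-5,6-diol | C#CCC[C@H](O)[C@](C)(O)CC[C@H]1OC1(C)C
F2 | step 8 | (1S,4E)-1-[(2R,5S)-5-(2-hydroxypropan-2-yl)-2-methyloxolan-2-yl]-5-iodo-4-methylpent-4-en-1-ol | I/C=C(\C)CC[C@H](O)[C@@]1(C)CC[C@@H](C(C)(C)O)O1
F3 | step 8 | bromo{[5-(methoxycarbonyl)-2-(pivaloyloxy)phenyl]methyl}zinc | COC(=O)c1ccc(OC(=O)C(C)(C)C)c(C[Zn]Br)c1
F4 | step 4 | trimethyl{[(2R)-6-methyl-2-[(2S)-oxiran-2-yl]hept-5-en-2-yl]oxy}silane | CC(C)=CCC[C@@](C)(O[Si](C)(C)C)[C@@H]1CO1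
F5 | step 4 | (5S,6R)-6,10-dimethyl-1-(trimethylsilyl)-6-[(trimethylsilyl)oxy]undec-9-en-1-yn-5-ol | C[Si](C)(C)C#CCC[C@H](O)[C@](C)(O[Si](C)(C)C)CCC=C(C)C
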